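**Strategy.** Everything rests on cutting the C3–C4 bond of the tetrahydrofuran ring. In one operation, titanocene(III) opens a terminal epoxide to a C3 radical that closes 5-exo onto a cinnamyl ether alkene, forming the ring and placing the C3 hydroxymethyl cis to the C4 benzyl and trans to the C2 aryl, the pattern of the target. The precursor is the (E)-O-benzylconiferyl ether of an erythro aryl(oxiranyl)methanol whose syringyl ring already carries, on O4, the erythro (7''S,8''R) guaiacylglycerol chain as a bis-TBS ether. C2 is fixed by Sharpless kinetic resolution; the side chain by an Evans syn aldol and Mitsunobu inversion at C7''.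

Key step: step 15

Locants: C2–C5 are the tetrahydrofuran carbons (C2 aryl, C3 CH2OH, C4 benzyl, C7' its benzylic CH2); C7''–C9'' are the side-chain carbons (C7'' carbinol, C8'' aryloxy CH, C9'' CH2OH).

Abbreviations: BnV = 4-(benzyloxy)-3-methoxyphenyl; Ar* = 3,5-dimethoxy-4-{[(1S,2R)-1-BnV-1,3-bis(tert-butyldimethylsilyloxy)propan-2-yl]oxy}phenyl.

Assumption: 4-bromo-2,6-dimethoxyphenol, 4-(benzyloxy)-3-methoxybenzaldehyde, (4S)-4-benzyl-1,3-oxazolidin-2-one and vinylmagnesium bromide are bought. The syringyl ring enters as the aryl bromide because an aldehyde on that ring would not survive the boron aldol; it is unmasked in step 9.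

Remark on stereochemistry: re-derived from the target, the ring is (2R,3S,4S) and the side chain (7''S,8''R), i.e. erythro. An Evans syn aldol gives the threo (7''R,8''R) pair, so C7'' is inverted in steps 6–7. In the key-step precursor the carbinol is (S) and the oxirane (R) (erythro); this is the same spatial arrangement as C2 (R) of the product, the descriptor changing only through CIP priorities.

Remark on protecting groups: the side-chain diol is carried as two TBS ethers and not as an acetal, so the end game needs only fluoride and hydrogen and no acid near the benzylic C–O bonds.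

**Route**

Step 1
Reactants: 1 4-bromo-2,6-dimethoxyphenol; 2 ethyl bromoacetate
Product: 4 2-(4-bromo-2,6-dimethoxyphenoxy)acetic acid, via ethyl 2-(4-bromo-2,6-dimethoxyphenoxy)acetate 3 (not isolated)
Conditions: K2CO3, acetone, reflux; then aq. NaOH, MeOH, rt; then aq. HCl
Reagents that add atoms: sodium hydroxide, [Na+].[OH-]
Why: Williamson ether synthesis of the phenoxide on a primary α-halo ester followed by saponification in the same pot; no stereocentre is involved.

Step 2
Reactants: 4 2-(4-bromo-2,6-dimethoxyphenoxy)acetic acid; 5 (4S)-4-benzyl-1,3-oxazolidin-2-one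
Product: 7 (4S)-4-benzyl-3-[2-(4-bromo-2,6-dimethoxyphenoxy)acetyl]-1,3-oxazolidin-2-one, via 2-(4-bromo-2,6-dimethoxyphenoxy)acetic pivalic anhydride 6 (not isolated)
Conditions: PivCl, Et3N, THF, −20 °C; then 5, LiCl, −20 °C to rt
Reagents that add atoms: none
Why: N-acylation of the oxazolidinone through the mixed pivalic anhydride should occur at the unhindered aryloxyacetyl carbonyl; the auxiliary stereocentre is untouched.

Step 3
Reactants: 7 the N-(aryloxyacetyl)oxazolidinone; 8 4-(benzyloxy)-3-methoxybenzaldehyde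
Product: 10 (4S)-4-benzyl-3-[(2S,3R)-3-BnV-2-(4-bromo-2,6-dimethoxyphenoxy)-3-hydroxypropanoyl]-1,3-oxazolidin-2-one, via (Z)-dibutylboron enolate of the imide 9 (not isolated)
Conditions: Bu2BOTf, i-Pr2NEt, CH2Cl2, −78 to 0 °C; then 8, −78 to 0 °C; pH 7 buffer, MeOH, H2O2
Reagents that add atoms: none
Why: Evans syn aldol reaction, in which the (Z)-boron enolate reacts through a closed Zimmerman–Traxler chair on the face away from the auxiliary benzyl group, setting C8'' with its final configuration and C7'' syn to it (threo, to be inverted in step 6).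

Step 4
Reactants: 10 the syn aldol adduct
Product: 11 (1R,2R)-1-BnV-2-(4-bromo-2,6-dimethoxyphenoxy)propane-1,3-diol (threo)
Conditions: LiBH4, H2O (1 equiv), THF, 0 °C
Reagents that add atoms: none
Why: Reductive cleavage of the N-acyloxazolidinone by borohydride at the exocyclic carbonyl should release the primary alcohol and the auxiliary without touching either stereocentre or the aryl bromide.

Step 5
Reactants: 11 the threo diol
Product: 12 (1R,2R)-1-BnV-2-(4-bromo-2,6-dimethoxyphenoxy)-3-(tert-butyldimethylsilyloxy)propan-1-ol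
Conditions: TBSCl (1.05 equiv), imidazole, CH2Cl2, 0 °C
Reagents that add atoms: tert-butyldimethylsilyl chloride, CC(C)(C)[Si](C)(C)Cl
Why: Silylation discriminates the primary C9'' hydroxyl from the hindered secondary benzylic one on steric grounds.

Step 6
Reactants: 12 the threo mono-TBS ether
Product: 13 (1S,2R)-1-BnV-2-(4-bromo-2,6-dimethoxyphenoxy)-3-(tert-butyldimethylsilyloxy)propyl 4-nitrobenzoate
Conditions: PPh3, DIAD, 4-nitrobenzoic acid, THF, 0 °C to rt
Reagents that add atoms: 4-nitrobenzoic acid, OC(=O)c1ccc(cc1)[N+](=O)[O-]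
Why: Mitsunobu esterification, in which SN2 displacement of the oxyphosphonium by the carboxylate inverts C7'' (R to S) and so converts the threo into the erythro series.

Step 7
Reactants: 13 the inverted 4-nitrobenzoate
Product: 14 (1S,2R)-1-BnV-2-(4-bromo-2,6-dimethoxyphenoxy)-3-(tert-butyldimethylsilyloxy)propan-1-ol (erythro)
Conditions: K2CO3, MeOH, 0 °C to rt
Reagents that add atoms: none
Why: Base-catalysed transesterification of the activated ester proceeds by acyl–oxygen cleavage, so the new C7'' configuration is kept, and the alkyl TBS ether and aryl bromide are inert.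

Step 8
Reactants: 14 the erythro alcohol
Product: 15 (1S,2R)-1-BnV-2-(4-bromo-2,6-dimethoxyphenoxy)-1,3-bis(tert-butyldimethylsilyloxy)propane (Ar*–Br)
Conditions: TBSOTf, 2,6-lutidine, CH2Cl2, −78 to 0 °C
Reagents that add atoms: tert-butyldimethylsilyl triflate, CC(C)(C)[Si](C)(C)OS(=O)(=O)C(F)(F)F
Why: Silyl triflate with a hindered base silylates the hindered secondary benzylic alcohol without breaking any bond to a stereocentre.

Step 9
Reactants: 15 Ar*–Br
Product: 17 Ar*–CHO (the side-chain-bearing syringaldehyde ether), via aryllithium Ar*–Li 16 (not isolated)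
Conditions: n-BuLi, THF, −78 °C; then DMF, −78 to 0 °C; aq. NH4Cl
Reagents that add atoms: N,N-dimethylformamide, CN(C)C=O
Why: Bromine–lithium exchange at −78 °C is faster than any deprotonation, and Bouveault formylation of the aryllithium with DMF gives the aldehyde on hydrolysis; silyl, benzyl and methyl ethers are stable.

Step 10
Reactants: 17 Ar*–CHO; 18 vinylmagnesium bromide
Product: 19 1-Ar*-prop-2-en-1-ol, both C1 epimers
Conditions: THF, −78 to 0 °C; aq. NH4Cl
Reagents that add atoms: none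
Why: Grignard 1,2-addition to a non-enolisable aldehyde; the remote side-chain stereocentres exert no control, so the two C1 epimers are expected in similar amounts and are differentiated in step 11.

Step 11
Reactants: 19 the epimeric allylic alcohols
Product: 20 (S)-Ar*[(2R)-oxiran-2-yl]methanol (erythro epoxy alcohol)
Conditions: Ti(Oi-Pr)4 (0.2 equiv), L-(+)-DIPT (0.25 equiv), t-BuOOH (0.55 equiv), 4 Å MS, CH2Cl2, −20 °C; aq. tartaric acid work-up
Reagents that add atoms: tert-butyl hydroperoxide, CC(C)(C)OO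
Why: Sharpless kinetic-resolution epoxidation, in which the L-(+)-tartrate catalyst should epoxidise only the (1R)-epimer (carbinol aryl on the face opposite to oxygen delivery) to the erythro oxirane (new centre R), leaving the (1S)-epimer to be removed by chromatography; this fixes the future C2, and at most half of 19 can be converted.

Step 12
Reactants: 8 4-(benzyloxy)-3-methoxybenzaldehyde; 18 vinylmagnesium bromide
Product: 21 rac-1-BnV-prop-2-en-1-ol
Conditions: THF, 0 °C; aq. NH4Cl
Reagents that add atoms: none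
Why: Grignard 1,2-addition to the aryl aldehyde; the racemic carbinol is acceptable because its stereocentre disappears in step 13.

Step 13
Reactants: 21 rac-1-BnV-prop-2-en-1-ol
Product: 22 (E)-1-(benzyloxy)-4-(3-bromoprop-1-en-1-yl)-2-methoxybenzene (O-benzylconiferyl bromide)
Conditions: PBr3 (0.4 equiv), Et2O, 0 °C; used crude at once
Reagents that add atoms: phosphorus tribromide, BrP(Br)Br
Why: Bromination with allylic transposition (SN2'/ion-pair collapse) of the secondary benzylic allylic alcohol should give the conjugated, thermodynamically preferred primary (E)-cinnamyl bromide.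

Step 14
Reactants: 20 the erythro epoxy alcohol; 22 O-benzylconiferyl bromide
Product: 23 (2R)-2-[(S)-Ar*{[(2E)-3-BnV-prop-2-en-1-yl]oxy}methyl]oxirane (the cyclisation precursor)
Conditions: NaH added to 20 + 22, Bu4NI (cat.), THF/DMF, 0 °C
Reagents that add atoms: none
Why: Williamson etherification of the secondary alkoxide with a reactive primary allylic bromide; in cold aprotic medium with the electrophile present from the start, alkylation should outrun Payne rearrangement, and the carbinol C–O bond is not broken, so C2 is retained.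

Step 15
Reactants: 23 the epoxy cinnamyl ether
Product: 24 [(2R,3S,4S)-2-Ar*-4-(4-benzyloxy-3-methoxybenzyl)oxolan-3-yl]methanol
Conditions: Cp2TiCl2 (2.5 equiv), Zn dust, THF, rt (gives Cp2TiCl); added slowly to 23 in THF, rt; then 0.5 M aq. HCl, 0 °C, brief
Reagents that add atoms: none
Why: Cp2TiCl transfers one electron to the oxirane oxygen and the C–O bond to the more substituted carbon breaks, giving the secondary C3 radical with a titanium alkoxide on the future hydroxymethyl group; this radical adds to the near alkene carbon of the cinnamyl ether, and the benzylic C7' radical is trapped by a second Cp2TiCl and protonated on work-up. The closest known reaction type is the titanocene(III) (Nugent–RajanBabu reagent) reductive epoxide opening with radical cyclisation of epoxy allyl ethers to 2-aryl-3-hydroxymethyl-4-benzyl tetrahydrofurans. The tetrahydrofuran ring closes in the 5-exo-trig mode by forming C3–C4. C3 is set trans to the C2 aryl because that group sits pseudo-equatorial in the chair-like (Beckwith–Houk) transition state and the planar radical keeps no memory of the oxirane configuration; C4 is set cis to the C3 substituent by the 1,5-cis preference of a 1-substituted hexenyl radical. The step needs cyclisation to outrun reduction of the C3 radical (which would lead to deoxygenation) and exo to beat endo closure; slow addition keeps Ti(III) dilute, and the styrene-type acceptor, which gives a benzylic radical, makes the 5-exo addition fast and regiochemically unambiguous.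

Step 16
Reactants: 24 the bis-TBS dibenzyl tetrahydrofuran
Product: 25 (1S,2R)-1-BnV-2-{4-[(2R,3S,4S)-4-(4-benzyloxy-3-methoxybenzyl)-3-(hydroxymethyl)oxolan-2-yl]-2,6-dimethoxyphenoxy}propane-1,3-diol
Conditions: TBAF (3 equiv), THF, 0 °C to rt; aq. NH4Cl
Reagents that add atoms: none
Why: Fluoride cleaves both TBS ethers through Si–F bond formation under near-neutral conditions, so no benzylic C–O bond should ionise and no stereocentre is affected.

Step 17
Reactants: 25 the dibenzyl ether triol
Product: 26 (1S,2R)-1-(4-hydroxy-3-methoxyphenyl)-2-{4-[(2R,3S,4S)-4-(4-hydroxy-3-methoxybenzyl)-3-(hydroxymethyl)oxolan-2-yl]-2,6-dimethoxyphenoxy}propane-1,3-diol (target)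
Conditions: H2 (1 atm), 10% Pd/C, EtOAc/MeOH, rt; stopped when 25 is consumed
Reagents that add atoms: none
Why: Catalytic hydrogenolysis removes the two aryl benzyl ethers, which should cleave much faster under neutral conditions than the benzylic ring ether or the benzylic alcohol.

**Compound list**

1 | 4-bromo-2,6-dimethoxyphenol | COc1cc(Br)cc(OC)c1O | starting material
2 | ethyl bromoacetate | CCOC(=O)CBr | starting material
3 | ethyl 2-(4-bromo-2,6-dimethoxyphenoxy)acetate | CCOC(=O)COc1c(OC)cc(Br)cc1OC | intermediate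
4 | 2-(4-bromo-2,6-dimethoxyphenoxy)acetic acid | OC(=O)COc1c(OC)cc(Br)cc1OC | intermediate
5 | (4S)-4-benzyl-1,3-oxazolidin-2-one | O=C1N[C@@H](Cc2ccccc2)CO1 | starting material
6 | 2-(4-bromo-2,6-dimethoxyphenoxy)acetic pivalic anhydride | CC(C)(C)C(=O)OC(=O)COc1c(OC)cc(Br)cc1OC | intermediate
7 | (4S)-4-benzyl-3-[2-(4-bromo-2,6-dimethoxyphenoxy)acetyl]-1,3-oxazolidin-2-one | COc1cc(Br)cc(OC)c1OCC(=O)N2[C@@H](Cc3ccccc3)COC2=O | intermediate
8 | 4-(benzyloxy)-3-methoxybenzaldehyde | COc1cc(C=O)ccc1OCc2ccccc2 | starting material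
9 | (Z)-dibutylboron enolate of 7 | CCCCB(CCCC)O/C(=C\Oc1c(OC)cc(Br)cc1OC)N2[C@@H](Cc3ccccc3)COC2=O | intermediate
10 | (4S)-4-benzyl-3-[(2S,3R)-3-(4-benzyloxy-3-methoxyphenyl)-2-(4-bromo-2,6-dimethoxyphenoxy)-3-hydroxypropanoyl]-1,3-oxazolidin-2-one | COc1cc(Br)cc(OC)c1O[C@H](C(=O)N2[C@@H](Cc3ccccc3)COC2=O)[C@H](O)c4ccc(OCc5ccccc5)c(OC)c4 | intermediate
11 | (1R,2R)-1-(4-benzyloxy-3-methoxyphenyl)-2-(4-bromo-2,6-dimethoxyphenoxy)propane-1,3-diol | COc1cc(Br)cc(OC)c1O[C@H](CO)[C@H](O)c2ccc(OCc3ccccc3)c(OC)c2 | intermediate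
12 | (1R,2R)-1-(4-benzyloxy-3-methoxyphenyl)-2-(4-bromo-2,6-dimethoxyphenoxy)-3-(tert-butyldimethylsilyloxy)propan-1-ol | COc1cc(Br)cc(OC)c1O[C@H](CO[Si](C)(C)C(C)(C)C)[C@H](O)c2ccc(OCc3ccccc3)c(OC)c2 | intermediate
13 | (1S,2R)-1-(4-benzyloxy-3-methoxyphenyl)-2-(4-bromo-2,6-dimethoxyphenoxy)-3-(tert-butyldimethylsilyloxy)propyl 4-nitrobenzoate | COc1cc(Br)cc(OC)c1O[C@H](CO[Si](C)(C)C(C)(C)C)[C@@H](OC(=O)c2ccc(cc2)[N+](=O)[O-])c3ccc(OCc4ccccc4)c(OC)c3 | intermediate
14 | (1S,2R)-1-(4-benzyloxy-3-methoxyphenyl)-2-(4-bromo-2,6-dimethoxyphenoxy)-3-(tert-butyldimethylsilyloxy)propan-1-ol | COc1cc(Br)cc(OC)c1O[C@H](CO[Si](C)(C)C(C)(C)C)[C@@H](O)c2ccc(OCc3ccccc3)c(OC)c2 | intermediate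
15 | (1S,2R)-1-(4-benzyloxy-3-methoxyphenyl)-2-(4-bromo-2,6-dimethoxyphenoxy)-1,3-bis(tert-butyldimethylsilyloxy)propane (Ar*–Br) | Brc1cc(OC)c(O[C@H](CO[Si](C)(C)C(C)(C)C)[C@@H](O[Si](C)(C)C(C)(C)C)c2ccc(OCc3ccccc3)c(OC)c2)c(OC)c1 | intermediate
16 | aryllithium Ar*–Li (lithium in place of bromine in 15) | [Li]c1cc(OC)c(O[C@H](CO[Si](C)(C)C(C)(C)C)[C@@H](O[Si](C)(C)C(C)(C)C)c2ccc(OCc3ccccc3)c(OC)c2)c(OC)c1 | intermediate
17 | 4-{[(1S,2R)-1-(4-benzyloxy-3-methoxyphenyl)-1,3-bis(tert-butyldimethylsilyloxy)propan-2-yl]oxy}-3,5-dimethoxybenzaldehyde (Ar*–CHO) | O=Cc1cc(OC)c(O[C@H](CO[Si](C)(C)C(C)(C)C)[C@@H](O[Si](C)(C)C(C)(C)C)c2ccc(OCc3ccccc3)c(OC)c2)c(OC)c1 | intermediate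
18 | vinylmagnesium bromide | C=C[Mg]Br | starting material
19 | 1-Ar*-prop-2-en-1-ol, both C1 epimers | OC(C=C)c1cc(OC)c(O[C@H](CO[Si](C)(C)C(C)(C)C)[C@@H](O[Si](C)(C)C(C)(C)C)c2ccc(OCc3ccccc3)c(OC)c2)c(OC)c1 | intermediate
20 | (S)-Ar*[(2R)-oxiran-2-yl]methanol (erythro) | O[C@@H](c1cc(OC)c(O[C@H](CO[Si](C)(C)C(C)(C)C)[C@@H](O[Si](C)(C)C(C)(C)C)c2ccc(OCc3ccccc3)c(OC)c2)c(OC)c1)[C@H]4CO4 | intermediate
21 | rac-1-(4-benzyloxy-3-methoxyphenyl)prop-2-en-1-ol | COc1cc(C(O)C=C)ccc1OCc2ccccc2 | intermediate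
22 | (E)-1-(benzyloxy)-4-(3-bromoprop-1-en-1-yl)-2-methoxybenzene | COc1cc(/C=C/CBr)ccc1OCc2ccccc2 | intermediate
23 | (2R)-2-[(S)-Ar*{[(2E)-3-(4-benzyloxy-3-methoxyphenyl)prop-2-en-1-yl]oxy}methyl]oxirane | COc1cc(/C=C/CO[C@@H](c2cc(OC)c(O[C@H](CO[Si](C)(C)C(C)(C)C)[C@@H](O[Si](C)(C)C(C)(C)C)c3ccc(OCc4ccccc4)c(OC)c3)c(OC)c2)[C@H]5CO5)ccc1OCc6ccccc6 | intermediate
24 | [(2R,3S,4S)-2-Ar*-4-(4-benzyloxy-3-methoxybenzyl)oxolan-3-yl]methanol | COc1cc(C[C@@H]2CO[C@@H](c3cc(OC)c(O[C@H](CO[Si](C)(C)C(C)(C)C)[C@@H](O[Si](C)(C)C(C)(C)C)c4ccc(OCc5ccccc5)c(OC)c4)c(OC)c3)[C@@H]2CO)ccc1OCc6ccccc6 | intermediate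
25 | (1S,2R)-1-(4-benzyloxy-3-methoxyphenyl)-2-{4-[(2R,3S,4S)-4-(4-benzyloxy-3-methoxybenzyl)-3-(hydroxymethyl)oxolan-2-yl]-2,6-dimethoxyphenoxy}propane-1,3-diol | COc1cc(C[C@@H]2CO[C@@H](c3cc(OC)c(O[C@H](CO)[C@@H](O)c4ccc(OCc5ccccc5)c(OC)c4)c(OC)c3)[C@@H]2CO)ccc1OCc6ccccc6 | intermediate
26 | (1S,2R)-1-(4-hydroxy-3-methoxyphenyl)-2-{4-[(2R,3S,4S)-4-(4-hydroxy-3-methoxybenzyl)-3-(hydroxymethyl)oxolan-2-yl]-2,6-dimethoxyphenoxy}propane-1,3-diol | COc1cc(C[C@@H]2CO[C@@H](c3cc(OC)c(O[C@H](CO)[C@@H](O)c4ccc(O)c(OC)c4)c(OC)c3)[C@@H]2CO)ccc1O | target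

**Count and risks**

Total steps: 17. Longest linear sequence: 15 (steps 1–11 and 14–17); steps 12–13 make the bromide used in step 14.

Steps most likely to fail:

1. Step 15. The C3 radical may be reduced by Ti(III) before it cyclises, leading to loss of the oxygen and an allylic ether, or the 3,4-cis preference may be eroded. Fallback: the same C3 radical is generated without titanium. Setting out from 23, the terminal oxirane carbon is opened with caesium pivalate (DMF, 80 °C) to the hydroxy pivalate F1. This is converted with phenyl chlorothionoformate, pyridine and DMAP into the O-phenyl thionocarbonate F2. Slow addition of Bu3SnH/AIBN in toluene at 80 °C should then give, by Barton–McCombie-type C–O homolysis and 5-exo cyclisation, the cyclised pivalate F3. DIBAL-H in CH2Cl2 at −78 °C removes the pivalate, and the route is rejoined at 24.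

2. Step 6. The activated benzylic hydroxyl may be lost by elimination to the enol ether, or the electron-rich benzylic oxyphosphonium may ionise so that inversion is incomplete. Fallback: oxidation–reduction in place of substitution. Setting out from 12, Dess–Martin periodinane (CH2Cl2, NaHCO3) gives the α-aryloxy ketone F4. It is reduced at once, to limit enolisation at C8'', with Zn(BH4)2 in Et2O at low temperature. Chelation of zinc between the carbonyl and the α-aryloxy oxygen should direct hydride to the face that gives the anti (erythro) alcohol, and the route is rejoined at 14.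

3. Step 11. The rate difference between the two carbinol epimers may be too small, or the slowly formed epoxy alcohol may be opened by the titanium Lewis acid. Fallback: the unwanted epimer is destroyed and the wanted one is epoxidised separately. Setting out from 19, the epoxidation is run with D-(−)-DIPT to beyond half conversion, so that the (1S)-epimer is consumed as the discarded epoxy alcohol F6 and the (1R)-allylic alcohol F5 is recovered. F5 is then epoxidised under hydroxyl direction with VO(acac)2/t-BuOOH (CH2Cl2, 0 °C), which should favour the erythro isomer. The minor threo oxirane epimer F7 is removed by chromatography, and the route is rejoined at 20.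

Further compounds
F1 | step 15 | (2R,3S)-3-Ar*-3-{[(2E)-3-(4-benzyloxy-3-methoxyphenyl)prop-2-en-1-yl]oxy}-2-hydroxypropyl pivalate | COc1cc(/C=C/CO[C@@H](c2cc(OC)c(O[C@H](CO[Si](C)(C)C(C)(C)C)[C@@H](O[Si](C)(C)C(C)(C)C)c3ccc(OCc4ccccc4)c(OC)c3)c(OC)c2)[C@H](O)COC(=O)C(C)(C)C)ccc1OCc5ccccc5
F2 | step 15 | O-phenyl thionocarbonate of F1 at the secondary hydroxyl | COc1cc(/C=C/CO[C@@H](c2cc(OC)c(O[C@H](CO[Si](C)(C)C(C)(C)C)[C@@H](O[Si](C)(C)C(C)(C)C)c3ccc(OCc4ccccc4)c(OC)c3)c(OC)c2)[C@H](OC(=S)Oc5ccccc5)COC(=O)C(C)(C)C)ccc1OCc6ccccc6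
F3 | step 15 | [(2R,3S,4S)-2-Ar*-4-(4-benzyloxy-3-methoxybenzyl)oxolan-3-yl]methyl pivalate | COc1cc(C[C@@H]2CO[C@@H](c3cc(OC)c(O[C@H](CO[Si](C)(C)C(C)(C)C)[C@@H](O[Si](C)(C)C(C)(C)C)c4ccc(OCc5ccccc5)c(OC)c4)c(OC)c3)[C@@H]2COC(=O)C(C)(C)C)ccc1OCc6ccccc6
F4 | step 6 | (2R)-1-(4-benzyloxy-3-methoxyphenyl)-2-(4-bromo-2,6-dimethoxyphenoxy)-3-(tert-butyldimethylsilyloxy)propan-1-one | COc1cc(Br)cc(OC)c1O[C@H](CO[Si](C)(C)C(C)(C)C)C(=O)c2ccc(OCc3ccccc3)c(OC)c2
F5 | step 11 | (1R)-1-Ar*-prop-2-en-1-ol (single epimer) | O[C@@H](c1cc(OC)c(O[C@H](CO[Si](C)(C)C(C)(C)C)[C@@H](O[Si](C)(C)C(C)(C)C)c2ccc(OCc3ccccc3)c(OC)c2)c(OC)c1)C=C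
F6 | step 11 | (R)-Ar*[(2S)-oxiran-2-yl]methanol (erythro, from the unwanted epimer) | O[C@H](c1cc(OC)c(O[C@H](CO[Si](C)(C)C(C)(C)C)[C@@H](O[Si](C)(C)C(C)(C)C)c2ccc(OCc3ccccc3)c(OC)c2)c(OC)c1)[C@@H]4CO4
F7 | step 11 | (S)-Ar*[(2S)-oxiran-2-yl]methanol (threo oxirane epimer of 20) | O[C@@H](c1cc(OC)c(O[C@H](CO[Si](C)(C)C(C)(C)C)[C@@H](O[Si](C)(C)C(C)(C)C)c2ccc(OCc3ccccc3)c(OC)c2)c(OC)c1)[C@@H]4CO4
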